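## Retrosynthetic overview

1. The target is cut at the C8–C9 allyl–allyl bond into a ring-bearing C15 allyl sulfone **9** and the C10 bromide **12** made from geranyl acetate. The 2E and 6E alkenes are bought, not made.
2. Sulfone **9** comes from allylic alcohol **6**, which comes from methyl ketone **3** by an E-selective Horner–Wadsworth–Emmons reaction (sets 10E).
3. Ketone **3** comes from the trans-fused bicyclic enol ether **2**, made from (E)-geranylacetone **1** by an enantioselective proton-initiated cation–olefin cyclization.
4. Ring order: the cyclohexane closes first (C–C bond), and the ketone oxygen then closes a temporary dihydropyran anti to that bond. Hydrolysing the dihydropyran reveals the tertiary alcohol. No other ring is formed.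

Assumption: isomerically pure (E)-geranylacetone is purchased, and recombinant squalene–hopene cyclase (AacSHC) is used as the chiral Brønsted-acid catalyst in step 1. This is the one non-standard reagent in the route. The absolute configuration it delivers, (4aS,8aS), is inferred from its hopene/ambrox A-ring selectivity.

## Route

**Step 1**
Reactants: **1**, (E)-geranylacetone
Product: **2**, (4aS,8aS)-2,5,5,8a-tetramethyl-4a,5,6,7,8,8a-hexahydro-4H-chromene
Conditions: AacSHC (E. coli whole cells), citrate buffer pH 6.0, 0.2% Triton X-100, 30 °C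
Reagents that add atoms: none
Why: Enzymatic protonative cation–olefin cyclization through a chair fold; the (E)-alkene attacks and the ketone oxygen traps the tertiary cation anti to the new C–C bond (trans fusion), and the enzyme fixes both stereocentres in the same facial sense as its hopene/ambrox A ring.

**Step 2**
Reactants: **2**
Product: **3**, 4-[(1S,2S)-2-hydroxy-2,6,6-trimethylcyclohexyl]butan-2-one
Conditions: oxalic acid (cat.), THF–H2O, 0 °C to rt; NaHCO3 work-up, used crude
Reagents that add atoms: water, O
Why: Enol-ether hydrolysis breaks only the O–C2 bond, so the C8a–O bond and both stereocentres are untouched.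

**Step 3**
Reactants: **3**; **4**, triethyl phosphonoacetate
Product: **5**, ethyl (2E)-5-[(1S,2S)-2-hydroxy-2,6,6-trimethylcyclohexyl]-3-methylpent-2-enoate
Conditions: **4** + NaH (1.0 equiv per phosphonate, pre-formed), THF, 0 to 50 °C; chromatography to remove the minor 2Z isomer
Reagents that add atoms: triethyl phosphonoacetate, CCOC(=O)CP(=O)(OCC)OCC
Why: Horner–Wadsworth–Emmons olefination of a methyl ketone is E-selective (expected about 4:1); with no excess NaH the tertiary OH stays un-ionised, which suppresses oxa-Michael closure.

**Step 4**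
Reactants: **5**
Product: **6**, (2E)-5-[(1S,2S)-2-hydroxy-2,6,6-trimethylcyclohexyl]-3-methylpent-2-en-1-ol
Conditions: DIBAL-H (3.5 equiv), CH2Cl2, −78 to 0 °C
Reagents that add atoms: none
Why: DIBAL 1,2-reduction of the enoate gives the allylic alcohol with the alkene geometry retained.

**Step 5**
Reactants: **6**
Product: **7**, (1S,2S)-2-[(3E)-5-chloro-3-methylpent-3-en-1-yl]-1,3,3-trimethylcyclohexan-1-ol
Conditions: MsCl, LiCl, 2,4,6-collidine, DMF, 0 °C; used directly
Reagents that add atoms: lithium chloride, [Li+].[Cl-] (MsCl is the activator)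
Why: Collington–Meyers chlorination (in situ allylic mesylate, SN2 by chloride) is selective for the primary allylic OH; the hindered tertiary OH is inert and there is no allylic transposition.

**Step 6**
Reactants: **7**; **8**, sodium benzenesulfinate
Product: **9**, (1S,2S)-1,3,3-trimethyl-2-[(3E)-3-methyl-5-(phenylsulfonyl)pent-3-en-1-yl]cyclohexan-1-ol
Conditions: PhSO2Na, NaI (cat.), DMF, rt
Reagents that add atoms: sodium benzenesulfinate, [Na+].[O-]S(=O)c1ccccc1
Why: SN2 S-alkylation of the sulfinate by the primary allylic chloride gives the E-allyl sulfone.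

**Step 7**
Reactants: **10**, geranyl acetate
Product: **11**, (2E,6E)-8-hydroxy-3,7-dimethylocta-2,6-dien-1-yl acetate
Conditions: SeO2 (0.1 equiv), t-BuOOH, salicylic acid (cat.), CH2Cl2, rt; then NaBH4, MeOH, 0 °C (returns over-oxidised enal)
Reagents that add atoms: selenium dioxide, O=[Se]=O, with tert-butyl hydroperoxide, CC(C)(C)OO (net one O)
Why: Sharpless SeO2 allylic oxidation (ene then [2,3] shift) hits the E-methyl of the electron-richer terminal alkene; the 2,3-alkene is deactivated by the allylic acetate.

**Step 8**
Reactants: **11**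
Product: **12**, (2E,6E)-8-bromo-3,7-dimethylocta-2,6-dien-1-yl acetate
Conditions: CBr4, PPh3, CH2Cl2, 0 °C
Reagents that add atoms: carbon tetrabromide, BrC(Br)(Br)Br
Why: Appel bromination of the primary allylic alcohol proceeds by SN2 without touching the acetate or the alkene geometry.

**Step 9**
Reactants: **9**; **12**
Product: **13**, (2E,6E,10E)-13-[(1S,2S)-2-hydroxy-2,6,6-trimethylcyclohexyl]-3,7,11-trimethyl-9-(phenylsulfonyl)trideca-2,6,10-trien-1-yl acetate (epimers at C9, irrelevant)
Conditions: n-BuLi (2.1 equiv), THF–DMPU, −78 °C; add **12**, −78 to −40 °C; NH4Cl quench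
Reagents that add atoms: none beyond **9** and **12**
Why: Julia/Biellmann-type α-alkylation of the allyl sulfone carbanion (as the alkoxide/carbanion dianion) by the allylic bromide is faster than attack on the acetate at −78 °C, and all alkene geometries are preserved.

**Step 10**
Reactants: **13**
Product: **14**, preluffariellolide A, (2E,6E,10E)-13-[(1S,2S)-2-hydroxy-2,6,6-trimethylcyclohexyl]-3,7,11-trimethyltrideca-2,6,10-trien-1-ol
Conditions: LiBHEt3 (6 equiv), THF, 0 °C, 30 min; then PdCl2(dppp) (5 mol %), 0 °C to rt
Reagents that add atoms: none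
Why: Super-Hydride first cleaves the acetate (so no Pd-allyl forms at C1), then Pd-catalysed reductive desulfonylation delivers hydride to the less substituted π-allyl terminus, keeping the 10E trisubstituted alkene in place.

## Compound list

1 | (E)-geranylacetone | CC(=O)CC/C=C(\C)CCC=C(C)C | starting material
2 | (4aS,8aS)-2,5,5,8a-tetramethyl-4a,5,6,7,8,8a-hexahydro-4H-chromene | CC1=CC[C@H]2C(C)(C)CCC[C@]2(C)O1 | intermediate
3 | 4-[(1S,2S)-2-hydroxy-2,6,6-trimethylcyclohexyl]butan-2-one | CC(=O)CC[C@H]1C(C)(C)CCC[C@]1(C)O | intermediate
4 | triethyl phosphonoacetate | CCOC(=O)CP(=O)(OCC)OCC | starting material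
5 | ethyl (2E)-5-[(1S,2S)-2-hydroxy-2,6,6-trimethylcyclohexyl]-3-methylpent-2-enoate | CCOC(=O)/C=C(\C)CC[C@H]1C(C)(C)CCC[C@]1(C)O | intermediate
6 | (2E)-5-[(1S,2S)-2-hydroxy-2,6,6-trimethylcyclohexyl]-3-methylpent-2-en-1-ol | OC/C=C(\C)CC[C@H]1C(C)(C)CCC[C@]1(C)O | intermediate
7 | (1S,2S)-2-[(3E)-5-chloro-3-methylpent-3-en-1-yl]-1,3,3-trimethylcyclohexan-1-ol | ClC/C=C(\C)CC[C@H]1C(C)(C)CCC[C@]1(C)O | intermediate
8 | sodium benzenesulfinate | [Na+].[O-]S(=O)c1ccccc1 | starting material
9 | (1S,2S)-1,3,3-trimethyl-2-[(3E)-3-methyl-5-(phenylsulfonyl)pent-3-en-1-yl]cyclohexan-1-ol | O=S(=O)(C/C=C(\C)CC[C@H]1C(C)(C)CCC[C@]1(C)O)c1ccccc1 | intermediate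
10 | geranyl acetate | CC(=O)OC/C=C(\C)CCC=C(C)C | starting material
11 | (2E,6E)-8-hydroxy-3,7-dimethylocta-2,6-dien-1-yl acetate | CC(=O)OC/C=C(\C)CC/C=C(\C)CO | intermediate
12 | (2E,6E)-8-bromo-3,7-dimethylocta-2,6-dien-1-yl acetate | CC(=O)OC/C=C(\C)CC/C=C(\C)CBr | intermediate
13 | C25 sulfone acetate (9-phenylsulfonyl, C9 epimers) | CC(=O)OC/C=C(\C)CC/C=C(\C)CC(/C=C(\C)CC[C@H]1C(C)(C)CCC[C@]1(C)O)S(=O)(=O)c1ccccc1 | intermediate
14 | preluffariellolide A | C/C(=C\CO)CC/C=C(\C)CC/C=C(\C)CC[C@H]1C(C)(C)CCC[C@]1(C)O | target

## Summary

Total steps: 10. Longest linear sequence: 8 (steps 1–6, 9, 10).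

Steps most likely to fail, with fallbacks:

- **Step 1 (enzymatic enantioselective cyclization: enzyme access, scale, conversion).** Fallback: set absolute configuration chemically. Make the (S)-terminal epoxide of geranylacetone by asymmetric dihydroxylation, mesylation and base closure, run a MeAlCl2 epoxy-olefin cyclization with the same ketone trapping, then remove the extra C3 hydroxyl by Barton–McCombie deoxygenation to rejoin at **3**. Alternatively, cyclize racemically with ClSO3H at −78 °C and resolve sulfone **9** by preparative chiral chromatography.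
- **Step 3 (HWE: only moderate E/Z, and the hydroxy ketone can re-close to the hemiketal or enol ether).** Fallback: convert **3** to the terminal alkyne (LDA, ClP(O)(OEt)2, then LDA; tertiary OH temporarily silylated), then Negishi Zr-catalysed carboalumination (Me3Al, Cp2ZrCl2) and paraformaldehyde to give **6** as a single E isomer.
- **Steps 9/10 (dianion alkylation next to an acetate; Pd/hydride desulfonylation with a free tertiary alkoxide could transpose the alkene or form a cyclic ether).** Fallback: reverse the polarity and change the reductive step. Couple chloride **7** (OH as TMS ether) with the anion of 8-(phenylsulfonyl)geranyl benzyl ether, then remove sulfonyl and benzyl together with Li/EtNH2 at −78 °C.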